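The constants used here belong to no real substance, and the outcome is calculated.

Watch the first seconds of this flask, then the slow climb of monomer in chains.

free monomer 0.050 M; initiator 5 mol%; time 5.0 min

    free monomer + living end → monomer in chains + living end, rate k1*[living end]*[free monomer] (k1 = 6.0 M⁻¹ s⁻¹)
    2 initiator → spent initiator A (k2 = 52 M⁻¹ s⁻¹)
    free monomer + initiator → living end + monomer in chains (k3 = 17 M⁻¹ s⁻¹)
    free monomer + initiator → spent initiator B (k4 = 7.2 M⁻¹ s⁻¹)

- whether the average number of monomer units in a chain (chains begun, living or dead) reaches 10 by 5.0 min (yes / no)
- average number of monomer units in a chain (chains begun, living or dead) at 5.0 min

- for a step with 2 of a species take k times the square, and two of it per event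
- the average divides the monomer in chains by the number of chains begun, living and dead together
- run time (flask): 5.0 min

I first compared what each way out took from the initiator at the charge: 0.850 s⁻¹ towards living ends, 0.360 s⁻¹ towards spent initiator B, and 0.260 s⁻¹ towards spent initiator A. In one extreme I held that last rate at its starting value throughout, and reckoned that 57.8% of the initiator began chains. In the other I set it to nil, and reckoned 70.2%.

I expected the real flask to lie between, because the last rate sinks with the initiator, whose lifetime at those starting rates I put at 0.680 s, while I put the lifetime of free monomer under growth, with the higher share of living ends, at 94.9 s. Summing over the fall of the initiator, with free monomer held at its charge, gave the chain share, the fraction of the initiator charge that ends as living ends: 63.6%. Growth was then pseudo-first-order in free monomer, and I reckoned an average of 29.6 at 5.0 min, past 10.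

The forecast said yes and 29.5, slightly below mine, with “the rest lost to the two side steps”.

This flask gave yes and 29.3, its average passing 10 units at 0.636 min. Living ends in this flask stood at 63.5% of the initiator charge, against my chain share of 63.6%, and half the turnover up to 5.0 min was done by 0.541 s for the step to spent initiator B, against 1.13 min for growth. For the flask with twice the initiator and all other amounts as they were, I reckoned a chain share of 58.4% and an average of 17.0; that flask stood at 16.7 at the end of the run.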